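Ring A (C1 OMe, C2 Me, C3=O, C4 OH, C5 tether, C6=O) is cut at C3–C4 and C5–C6. Atoms C6, C1, C2 and C3 come as a methoxy(methyl)maleoyl fragment bound through both acyl carbons to trivalent cobalt, whereas C4 and C5 are supplied by the terminal alkyne that caps the fourteen-methylene tether. One Lewis-acid-promoted metallacycle–alkyne annulation forges both bonds and the complete quinone ring, with OMe and Me already vicinal and C4 left as C–H for later oxygenation. Its partners are a phosphine-free dimethylglyoxime/pyridine maleoylcobalt chloride and a hexadec-15-ynyl arene holding ring B as a tetraacetate. Acetoxylation at C4 and one global methanolysis with air oxidation then release both hydroxyquinones.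

Key step: step 10

Assumption: the Lewis-acid-promoted insertion is taken to bond the unsubstituted alkyne carbon to the C3 acyl carbon (tether para to methyl). The target has no stereocentre, and racemic intermediates are written without configuration unless noted.

Step 1
Reactants: 1 dimethyl squarate
Product: 3 3-methoxy-4-methylcyclobut-3-ene-1,2-dione, via lithium alkoxide adduct 2 (not isolated)
Conditions: MeLi, THF, −78 °C; (CF3CO)2O, −78 °C; aq. NH4Cl, → rt
Reagents that add atoms: methyllithium, [Li]C; water, O
Why: 1,2-Addition of MeLi to one squarate carbonyl, trifluoroacetylation of the alkoxide, and hydrolytic collapse of the resulting cyclobutenyl cation with loss of methanol make up the standard squarate-to-cyclobutenedione sequence.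

Step 2
Reactants: 3 3-methoxy-4-methylcyclobut-3-ene-1,2-dione
Product: 4 chlorobis(triphenylphosphine) methoxy(methyl)maleoylcobalt, CoCl(PPh3)2[C(O)C(OMe)=C(Me)C(O)]
Conditions: CoCl(PPh3)3, toluene, rt → 40 °C, Ar
Reagents that add atoms: CoCl(PPh3)3, Cl[Co-3]([P+](c1ccccc1)(c1ccccc1)c1ccccc1)([P+](c1ccccc1)(c1ccccc1)c1ccccc1)[P+](c1ccccc1)(c1ccccc1)c1ccccc1
Why: Oxidative addition of monovalent cobalt into the strained bond between the two carbonyl carbons of a cyclobutenedione is the established entry to maleoylcobalt complexes and should give the five-membered trivalent cobalt diacyl with loss of one phosphine.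

Step 3
Reactants: 4 chlorobis(triphenylphosphine) methoxy(methyl)maleoylcobalt
Product: 5 chloro(dimethylglyoxime)(pyridine) methoxy(methyl)maleoylcobalt, CoCl(dmgH2)(py)[C(O)C(OMe)=C(Me)C(O)]
Conditions: dimethylglyoxime, pyridine, rt
Reagents that add atoms: dimethylglyoxime, C/C(=N\O)/C(=N/O)/C; pyridine, c1ccncc1
Why: Known ligand substitution by the chelating dioxime and pyridine expels both phosphines, giving an octahedral complex whose labile pyridine opens a site for the alkyne and removing PPh3 that would otherwise add to the quinone product.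

Step 4
Reactants: 6 2,5-dihydroxy-1,4-benzoquinone
Product: 8 1,2,4,5-tetrakis(methoxymethoxy)benzene, via benzene-1,2,4,5-tetrol 7 (not isolated)
Conditions: H2 (1 atm), PtO2, THF, rt; filter under Ar; NaH, MOMCl, THF–DMF, 0 °C → rt
Reagents that add atoms: chloromethyl methyl ether, COCCl
Why: Catalytic hydrogenation of the quinone followed directly by fourfold Williamson-type O-alkylation under argon protects the air-sensitive tetrol without handling it.

Step 5
Reactants: 8 1,2,4,5-tetrakis(methoxymethoxy)benzene
Product: 10 1,2,4,5-tetrakis(methoxymethoxy)-3-methylbenzene, via aryllithium 9 (not isolated)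
Conditions: n-BuLi (1.05 equiv), THF, 0 °C; MeI, −78 °C → rt
Reagents that add atoms: iodomethane, CI
Why: Directed ortho-metalation removes a proton flanked by two chelating OMOM groups, one equivalent of base stops at the monolithio stage, and SN2 capture by MeI installs the ring B methyl group.

Step 6
Reactants: 11 tetradecane-1,14-diol
Product: 12 1,14-dibromotetradecane
Conditions: 48% aq. HBr, conc. H2SO4, reflux
Reagents that add atoms: hydrogen bromide, Br
Why: Double acid-promoted SN2 substitution of protonated primary alcohols by bromide is the classical route to α,ω-dibromoalkanes.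

Step 7
Reactants: 10 1,2,4,5-tetrakis(methoxymethoxy)-3-methylbenzene; 12 1,14-dibromotetradecane
Product: 14 1-(14-bromotetradecyl)-2,3,5,6-tetrakis(methoxymethoxy)-4-methylbenzene, via methylated aryllithium 13 (not isolated)
Conditions: n-BuLi, THF, 0 °C; cannulate into 12 (3 equiv), THF–DMPU, −20 °C → rt
Reagents that add atoms: none
Why: A second directed ortho-metalation at the only remaining ring C–H and SN2 alkylation follow the usual practice for tetraalkoxybenzenes, and inverse addition to an excess of the symmetrical dibromide suppresses double arylation.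

Step 8
Reactants: 14 1-(14-bromotetradecyl)-2,3,5,6-tetrakis(methoxymethoxy)-4-methylbenzene
Product: 15 1-(hexadec-15-yn-1-yl)-2,3,5,6-tetrakis(methoxymethoxy)-4-methylbenzene
Conditions: LiC≡CH·H2NCH2CH2NH2, DMSO–THF, rt
Reagents that add atoms: lithium acetylide–ethylenediamine complex, [Li]C#C.NCCN
Why: SN2 displacement of a primary bromide by lithium acetylide in DMSO is the classical terminal alkyne synthesis, and the MOM acetals are inert to base.

Step 9
Reactants: 15 1-(hexadec-15-yn-1-yl)-2,3,5,6-tetrakis(methoxymethoxy)-4-methylbenzene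
Product: 17 3-(hexadec-15-yn-1-yl)-6-methylbenzene-1,2,4,5-tetrayl tetraacetate, via alkynyl tetrol 16 (not isolated)
Conditions: conc. HCl (cat.), MeOH–THF, 45 °C, Ar; evaporate; Ac2O, pyridine, Zn dust, rt, Ar
Reagents that add atoms: acetic anhydride, CC(=O)OC(C)=O
Why: Acid-catalysed transacetalisation to methanol frees the four phenols and immediate peracetylation under argon, with Zn dust present only to return adventitious quinone by reductive acetylation, gives a fully substituted aryl tetraacetate while the alkyne stays untouched.

Step 10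
Reactants: 5 chloro(dimethylglyoxime)(pyridine) methoxy(methyl)maleoylcobalt (1.5 equiv); 17 3-(hexadec-15-yn-1-yl)-6-methylbenzene-1,2,4,5-tetrayl tetraacetate
Product: 18 2-methoxy-3-methyl-6-[14-(2,3,5,6-tetraacetoxy-4-methylphenyl)tetradecyl]-1,4-benzoquinone
Conditions: SnCl4 (about 3 equiv), CH2Cl2, 0 °C → rt, Ar; H2O quench, work-up in air
Reagents that add atoms: none
Why: SnCl4 binds the more basic C3 acyl oxygen (a vinylogous ester through the C1 methoxy group) and labilises pyridine, so the alkyne enters the coordination sphere of trivalent cobalt and inserts into the Co–C3 bond with its unsubstituted carbon becoming C4, giving a seven-membered cobaltacycle. Reductive elimination then joins C5 to the C6 acyl carbon and expels monovalent cobalt, so ring A closes as a six-membered carbocycle by migratory insertion followed by C–C reductive elimination in an intermolecular four-plus-two annulation. The closest known reaction type is the Lewis-acid-promoted quinone synthesis from dimethylglyoxime maleoylcobalt complexes and terminal alkynes, which is established for 2-methoxy-3-methylbenzoquinones. No stereocentre is created. The selectivity required is regiochemical (tether on C5, next to C6 and para to methyl); it rests on the electronic difference between the two acyl carbons, sharpened by the Lewis acid, and on the polarisation of a terminal alkyne that places developing positive charge on its substituted carbon, and the sense is to be verified beforehand with hexadec-1-yne. Chemoselectivity is secured because ring B is fully substituted and offers no Fries or Friedel–Crafts site, its acetates only tie up Lewis acid that the excess SnCl4 covers, and the phosphine was removed in step 3.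

Step 11
Reactants: 18 2-methoxy-3-methyl-6-[14-(2,3,5,6-tetraacetoxy-4-methylphenyl)tetradecyl]-1,4-benzoquinone
Product: 19 heptaacetate, 3,4,6-triacetoxy-1-methoxy-2-methyl-5-[14-(2,3,5,6-tetraacetoxy-4-methylphenyl)tetradecyl]benzene
Conditions: Ac2O, BF3·OEt2 (cat.), rt → 40 °C
Reagents that add atoms: acetic anhydride, CC(=O)OC(C)=O
Why: In the Thiele–Winter acetoxylation the acid-activated quinone accepts acetate at its only C–H carbon C4, which is β to the C6 carbonyl that the methoxy group does not deactivate, and enolisation plus acetylation trap the triacetate while the ring B acetates are inert.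

Step 12
Reactants: 19 heptaacetate
Product: 21 2-hydroxy-5-methoxy-6-methyl-3-[14-(2,5-dihydroxy-4-methyl-3,6-dioxocyclohexa-1,4-dien-1-yl)tetradecyl]-1,4-benzoquinone (CNP0130251.0), via heptaphenol 20 (not isolated)
Conditions: K2CO3, dry MeOH, 0 °C → rt, open to air; then 1 M HCl
Reagents that add atoms: none
Why: Zemplén-type transesterification removes all seven aryl acetates, the liberated hydroxyhydroquinone and tetrol rings autoxidise in basic methanol to hydroxyquinone anions whose charge shields them from further attack, and methoxide exchange at C1 is degenerate so the methyl ether should persist.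

Compound list
1 | dimethyl squarate (3,4-dimethoxycyclobut-3-ene-1,2-dione) | COC1=C(OC)C(=O)C1=O | starting material
2 | lithium 2,3-dimethoxy-1-methyl-4-oxocyclobut-2-en-1-olate (racemic) | [Li+].[O-]C1(C)C(OC)=C(OC)C1=O | intermediate
3 | 3-methoxy-4-methylcyclobut-3-ene-1,2-dione | COC1=C(C)C(=O)C1=O | intermediate
4 | CoCl(PPh3)2[C(O)C(OMe)=C(Me)C(O)], five-membered trivalent cobalt diacyl | COC1=C(C)C(=O)[Co-2](Cl)([P+](c2ccccc2)(c2ccccc2)c2ccccc2)([P+](c2ccccc2)(c2ccccc2)c2ccccc2)C1=O | intermediate
5 | CoCl(dmgH2)(py)[C(O)C(OMe)=C(Me)C(O)], octahedral trivalent cobalt diacyl | COC1=C(C)C(=O)[Co-3]2(Cl)([n+]3ccccc3)([N+](O)=C(C)C(C)=[N+]2O)C1=O | intermediate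
6 | 2,5-dihydroxy-1,4-benzoquinone | O=C1C=C(O)C(=O)C=C1O | starting material
7 | benzene-1,2,4,5-tetrol | Oc1cc(O)c(O)cc1O | intermediate
8 | 1,2,4,5-tetrakis(methoxymethoxy)benzene | COCOc1cc(OCOC)c(OCOC)cc1OCOC | intermediate
9 | 2,3,5,6-tetrakis(methoxymethoxy)phenyllithium | [Li]c1c(OCOC)c(OCOC)cc(OCOC)c1OCOC | intermediate
10 | 1,2,4,5-tetrakis(methoxymethoxy)-3-methylbenzene | Cc1c(OCOC)c(OCOC)cc(OCOC)c1OCOC | intermediate
11 | tetradecane-1,14-diol | OCCCCCCCCCCCCCCO | starting material
12 | 1,14-dibromotetradecane | BrCCCCCCCCCCCCCCBr | intermediate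
13 | 2,3,5,6-tetrakis(methoxymethoxy)-4-methylphenyllithium | [Li]c1c(OCOC)c(OCOC)c(C)c(OCOC)c1OCOC | intermediate
14 | 1-(14-bromotetradecyl)-2,3,5,6-tetrakis(methoxymethoxy)-4-methylbenzene | BrCCCCCCCCCCCCCCc1c(OCOC)c(OCOC)c(C)c(OCOC)c1OCOC | intermediate
15 | 1-(hexadec-15-yn-1-yl)-2,3,5,6-tetrakis(methoxymethoxy)-4-methylbenzene | C#CCCCCCCCCCCCCCCc1c(OCOC)c(OCOC)c(C)c(OCOC)c1OCOC | intermediate
16 | 3-(hexadec-15-yn-1-yl)-6-methylbenzene-1,2,4,5-tetrol | C#CCCCCCCCCCCCCCCc1c(O)c(O)c(C)c(O)c1O | intermediate
17 | 3-(hexadec-15-yn-1-yl)-6-methylbenzene-1,2,4,5-tetrayl tetraacetate | C#CCCCCCCCCCCCCCCc1c(OC(C)=O)c(OC(C)=O)c(C)c(OC(C)=O)c1OC(C)=O | intermediate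
18 | 2-methoxy-3-methyl-6-[14-(2,3,5,6-tetraacetoxy-4-methylphenyl)tetradecyl]-1,4-benzoquinone | COC1=C(C)C(=O)C=C(CCCCCCCCCCCCCCc2c(OC(C)=O)c(OC(C)=O)c(C)c(OC(C)=O)c2OC(C)=O)C1=O | intermediate
19 | heptaacetate, 3,4,6-triacetoxy-1-methoxy-2-methyl-5-[14-(2,3,5,6-tetraacetoxy-4-methylphenyl)tetradecyl]benzene | COc1c(C)c(OC(C)=O)c(OC(C)=O)c(CCCCCCCCCCCCCCc2c(OC(C)=O)c(OC(C)=O)c(C)c(OC(C)=O)c2OC(C)=O)c1OC(C)=O | intermediate
20 | heptaphenol, 3-[14-(2,3,5-trihydroxy-6-... written in full: 5-methoxy-6-methyl-3-[14-(2,3,5,6-tetrahydroxy-4-methylphenyl)tetradecyl]benzene-1,2,4-triol | COc1c(C)c(O)c(O)c(CCCCCCCCCCCCCCc2c(O)c(O)c(C)c(O)c2O)c1O | intermediate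
21 | 2-hydroxy-5-methoxy-6-methyl-3-[14-(2,5-dihydroxy-4-methyl-3,6-dioxocyclohexa-1,4-dien-1-yl)tetradecyl]-1,4-benzoquinone (CNP0130251.0) | COC1=C(C)C(=O)C(O)=C(CCCCCCCCCCCCCCC2=C(O)C(=O)C(C)=C(O)C2=O)C1=O | target

Total step count: 12. Longest linear sequence: 8 steps (4, 5, 7, 8, 9, 10, 11, 12) from 6.

Steps most likely to fail

Step 10. The alkyne may insert in the opposite sense. The annulation may also stall because the acetates and the glyoxime ligand sequester the Lewis acid.
- The fallback builds ring A by cyclobutenone ring expansion, where connectivity fixes the regiochemistry. It sets out from 1 and from the MOM-protected alkyne 15.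
- Alkoxide 2, generated as in step 1, is trifluoroacetylated and quenched with dry methanol in place of water. This gives 3,4,4-trimethoxy-2-methylcyclobut-2-en-1-one F1, in which only the carbonyl next to the methyl-bearing carbon is free.
- The lithium acetylide of 15 (n-BuLi, THF, −78 °C) adds to that carbonyl to give the racemic 1-alkynyl-3,4,4-trimethoxy-2-methylcyclobut-2-en-1-ol F2.
- Oxalic acid on wet silica unmasks the ketal to the racemic 4-alkynyl-4-hydroxy-2-methoxy-3-methylcyclobut-2-en-1-one F3.
- Heating in toluene triggers the Moore rearrangement: electrocyclic opening to the enynyl ketene, six-membered closure and hydrogen transfer. It should give the MOM-protected quinone F4 with the same C3–C4 and C5–C6 bonds.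
- Ac2O/BF3·OEt2 then acetolyses the four aryl MOM acetals and performs the Thiele–Winter addition in one medium. The detour comes back at heptaacetate 19.

Step 11. Conjugate addition to a trisubstituted, methoxy-donated quinone may be sluggish, and prolonged acid exposure may erode the methyl ether.
- The fallback sets out from 18 and replaces acid-catalysed acetoxylation by nucleophilic epoxidation and isomerisation.
- A Weitz–Scheffer-type epoxidation (t-BuOOH, DBU, one equivalent each, CH2Cl2, −20 °C) attacks C4, the β-carbon of the more electrophilic enone. It gives the racemic cis-fused 4,5-epoxide F5.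
- Acid (p-TsOH or BF3·OEt2, CH2Cl2) promotes enolisation at C4 with opening of the C5–O bond, as in the classical conversion of 2-alkylquinone epoxides into hydroxyquinones. The product is the ring A hydroxyquinone with ring B still a tetraacetate, F6.
- The conditions of step 12 then free and oxidise ring B only, and the detour comes back at 21.

Step 12. The C1 methoxy group may be displaced by adventitious hydroxide, and peroxide formed during basic autoxidation may degrade the rings.
- The fallback sets out from 19 and separates deprotection from oxidation.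
- LiAlH4 (THF, 0 °C, Ar) cleaves the acetates reductively while no quinone is present. Quenching with degassed dilute HCl gives heptaphenol 20, now isolated under argon.
- Aqueous FeCl3 in acetone at 0 °C oxidises both rings under non-basic conditions, and the detour comes back at 21. It makes no compound outside the list (F0).

Further compounds
F1 | step 10 | 3,4,4-trimethoxy-2-methylcyclobut-2-en-1-one | COC1=C(C)C(=O)C1(OC)OC
F2 | step 10 | 3,4,4-trimethoxy-2-methyl-1-{16-[2,3,5,6-tetrakis(methoxymethoxy)-4-methylphenyl]hexadec-1-yn-1-yl}cyclobut-2-en-1-ol (racemic) | COC1=C(C)C(O)(C#CCCCCCCCCCCCCCCc2c(OCOC)c(OCOC)c(C)c(OCOC)c2OCOC)C1(OC)OC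
F3 | step 10 | 4-hydroxy-2-methoxy-3-methyl-4-{16-[2,3,5,6-tetrakis(methoxymethoxy)-4-methylphenyl]hexadec-1-yn-1-yl}cyclobut-2-en-1-one (racemic) | COC1=C(C)C(O)(C#CCCCCCCCCCCCCCCc2c(OCOC)c(OCOC)c(C)c(OCOC)c2OCOC)C1=O
F4 | step 10 | 2-methoxy-3-methyl-6-{14-[2,3,5,6-tetrakis(methoxymethoxy)-4-methylphenyl]tetradecyl}-1,4-benzoquinone | COC1=C(C)C(=O)C=C(CCCCCCCCCCCCCCc2c(OCOC)c(OCOC)c(C)c(OCOC)c2OCOC)C1=O
F5 | step 11 | cis-fused 4,5-epoxide of quinone 18 (racemic, one enantiomer drawn) | COC1=C(C)C(=O)[C@@H]2O[C@]2(CCCCCCCCCCCCCCc3c(OC(C)=O)c(OC(C)=O)c(C)c(OC(C)=O)c3OC(C)=O)C1=O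
F6 | step 11 | 2-hydroxy-5-methoxy-6-methyl-3-[14-(2,3,5,6-tetraacetoxy-4-methylphenyl)tetradecyl]-1,4-benzoquinone | COC1=C(C)C(=O)C(O)=C(CCCCCCCCCCCCCCc2c(OC(C)=O)c(OC(C)=O)c(C)c(OC(C)=O)c2OC(C)=O)C1=O
F0 | step 12 | none | none
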